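## Analysis of the target

The target 22 is a 2,3-dihydro-1-benzofuran in which aromatic ring A (C3a, C4 to C7, C7a) is fused to the oxygen ring B (O1, C2, C3); C7 carries a methoxy group and C5 a three-carbon chain that ends in a hydrogen sulfate. C2 carries ring C (4-hydroxy-3-methoxyphenyl) and C3 carries the hydroxymethyl carbon C9. The only stereocentres are C2 (S) and C3 (R); they are neighbours, and the aryl group on C2 and the CH2OH group on C3 are trans. The sensitive points are the alkyl hydrogen sulfate (solvolysed by acid, so it must be made after the last acidic step and kept as a salt), the O1–C2 bond (a benzylic aryl ether para to the ring C oxygen, which ionises in acid and can be hydrogenolysed) and the free phenol. There are two primary alcohols and only the one on the chain is sulfated, so the two must be told apart throughout. The real difficulty is the absolute configuration at C3, a carbon with aryl, CH2O and alkyl substituents and no heteroatom to guide a reagent; C2 is easier, because the trans ring is the preferred outcome whenever O1–C2 forms reversibly. The plan rests on C2 and C3 being a vicinal pair in which each carbon carries one aryl ring (ring C on C2, C3a of ring A on C3) and C2 carries an oxygen as well: this is the pattern left when two different aryl groups are added anti across a C2=C3 alkenylboron unit and boron on C2 is then exchanged for oxygen. That oxygen cannot itself be O1, because O1 has to be bonded to C7a of ring A, so it serves as the leaving group and the phenol oxygen already on C7a closes ring B.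

## Retrosynthetic reasoning

**Sulfate and benzyl groups (22 to 21 to 20).** The O–S bond and the two O–benzyl bonds are cut first. The sulfate cannot survive acid, so it is introduced on 20, where the chain hydroxyl is the only free OH, and the benzyl ethers on the ring C phenol and on O9 are removed afterwards under neutral conditions. The forward steps must sulfate one alcohol cleanly and then cleave two benzyl ethers without opening the O1–C2 bond.

**Ring B (20 to 18 through 19).** The O1–C2 bond is cut. C2 is benzylic and para to the ring C oxygen, so a C2–O bond can be exchanged by ionisation, and the nucleophile is the C7a phenol, which is masked in 18 as an acetal. Because the closure runs through a planar cation and is reversible, either C2 epimer leads to the trans ring. The precursor therefore has to deliver only C3 with certainty. The same acid also frees the chain alcohol from its silyl ether, which prepares the sulfation. The forward reaction must ionise C2, close the five-membered ring and avoid loss of the C3 hydrogen.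

**C2–O from C2–B (18 to 17).** The C2 hydroxyl is traced to a boronic ester, since C–B oxidation is stereoretentive and mild. This gives C2 a substituent that can organise the carbon–carbon bond formation in the step before.

**Key disconnection (17 to 7, 14 and 15 through 16).** Two bonds are cut at once: C2 to ring C and C3 to C3a. Rings A and C then arrive as finished arenes with all their substituents, and the three carbons C2, C3 and C9 come from one alkenylboron piece. Cutting C2–C3 instead (an aldol-type plan) would need a stoichiometric auxiliary to set C3, and cutting inside ring A would leave methoxy and chain to be added later. The forward reaction joins aryllithium 15, alkenylboronate 14 and triflate 7 through borate 16, and it must let the metallate shift win over direct coupling, select one face of the alkene and avoid β-elimination at C9. For that reason 14 is the ester of the hindered di-tertiary diol 11 and not of a smaller diol, because a β-substituent on the alkenyl group otherwise tips such borates toward plain transmetallation.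

**Ring A partner (7 back to 1).** The triflate and silyl groups are removed on paper (7 to 6 to 5), and the chain is cut between its first and second carbon (5 to 4 to 3 to 2), so that the formyl carbon of 1 becomes the benzylic CH2 and an olefination brings the other two carbons. The two phenols of 1 are told apart by acidity: the one para to the formyl group is alkylated first and becomes O1 (2), the other is left for the triflate that marks C3a.

**Boron and ring C partners (14 to 12 and 11; 11 to 10; 15 to 9 to 8).** The B–C bond of 14 is cut to alkyne 12 by hydroboration, which fixes the E geometry, and the diol 11 comes from diketone 10 by double methyl addition. The aryllithium 15 comes from bromide 9 by halogen–lithium exchange, and 9 from phenol 8 by benzylation.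

## Alternatives that were turned down

**Alternative 1:** The bonds made last are O1–C2 and C3–H. The trisubstituted stilbene A1 (ring C on C2, ring A and the acetoxymethyl group on C3, both phenols free) would be treated with a confined chiral imidodiphosphorimidate acid. Proton transfer to C3 gives the ring C para-quinone methide cation, and the C7a phenol adds to C2 to give the trans dihydrobenzofuran acetate A2.
- For it: it is the shortest plan, one catalytic step sets both centres and closes ring B from an achiral alkene, ring C needs no protection, and no organometallic reagent is used. On step count and atom economy it is stronger than the chosen route.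
- Against it: the enantio-determining event is protonation of a 1,2-diaryl alkene whose two faces differ only through remote substituents, and both phenols and the acetate can bind the catalyst anion in competing ways. The acid must be strong enough to protonate the stilbene, so the cation can lose the C3 proton and be re-protonated, and C3 can be scrambled by the reagent that sets it. Any achiral acid present gives racemic product.
- Comparison: the chosen route reaches the same C2 cation from an alcohol under much weaker acid, with C3 already fixed in a C–C bond-forming step under ligand control. It pays for that with more steps.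

**Alternative 2:** The bonds cut are C3a–C7a, C4–C5 and C6–C7, so ring A is built by a (2+2+2) cyclotrimerisation. The tethered diyne A3, which carries a triethylsilyl-capped ynol ether on O1 and an ethynyl group on C3, would be combined with the pentynyl silyl ether A4 on a cationic bisphosphine complex of monovalent rhodium to give the 7-silyl dihydrobenzofuran A5.
- For it: rings A and B form together, and the O1–C2 bond and the trans relationship exist before the key step and are never exposed to an ionising ring closure. On that point it is stronger than the chosen route.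
- Against it: the key step creates no stereocentre, so both must be built into A3 by a separate asymmetric sequence, with C3 as a propargylic centre. The silyl ynol ether of a secondary benzylic alcohol is a fragile intermediate. The position of the chain (C5 or C6) depends only on the silyl group, and C7 emerges as C–Si and must still be turned into C–OMe.
- Comparison: it needs more steps before and after the key step. The chosen route buys ring A complete from a benzaldehyde and spends its key step on the stereocentres.

**Alternative 3:** The bonds cut are C3a–C4 and C7–C7a, so ring A is built on a lactone. The silyl ketene acetal A6 of a trans 4,5-disubstituted butyrolactone would act through its C3a=C7a bond as an electron-rich dienophile toward the bromo-pyranone ester A7, and decarboxylative cycloreversion with loss of the silyloxy group would leave the aromatic bromo ester A8.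
- For it: both stereocentres sit in a lactone whose trans form is preferred and accessible by established asymmetric lactone chemistry, ring B is present from the start, and the polar cycloaddition should be regioselective. On the security of C2 and of ring B it is as strong as or stronger than the chosen route.
- Against it: A8 has the wrong groups on ring A, so C5 needs a two-carbon homologation of the ester (about four steps) and C7 a bromide-to-methoxy exchange. The acid-sensitive ketene acetal must survive a thermal cycloaddition, and the lactone itself costs several steps.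
- Comparison: it is clearly longer after the key step. The chosen route is convergent and brings ring A fully substituted.

Key step: step 10

Remark 1: the antipode of the Mandyphos ligand is chosen according to the configuration found at C3 of 18 on the first run; both antipodes are commercial.
Remark 2: the hydrogen sulfate is handled and isolated as its sodium salt in steps 13 and 14; names and SMILES show the free acid as the target is drawn.

## Route

Step 1
Reactants: 1 5-hydroxyvanillin (3,4-dihydroxy-5-methoxybenzaldehyde)
Product: 2 3-hydroxy-5-methoxy-4-(methoxymethoxy)benzaldehyde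
Conditions: MOMCl (1.05 equiv), K2CO3 (1.1 equiv), acetone, 0 °C → rt
Reagents that add atoms: chloromethyl methyl ether, COCCl
Why: Williamson-type O-alkylation; the 4-hydroxyl is para to the formyl group and is the more acidic phenol, so one equivalent of carbonate gives mainly its phenoxide and the acetal goes on the oxygen that becomes O1, leaving the 3-hydroxyl for the triflate.

Step 2
Reactants: 2 3-hydroxy-5-methoxy-4-(methoxymethoxy)benzaldehyde
Product: 3 ethyl (E)-3-[3-hydroxy-5-methoxy-4-(methoxymethoxy)phenyl]prop-2-enoate
Conditions: Ph3P=CHCO2Et (1.2 equiv), toluene, 80 °C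
Reagents that add atoms: ethyl (triphenylphosphoranylidene)acetate, CCOC(=O)C=P(c1ccccc1)(c1ccccc1)c1ccccc1
Why: Wittig olefination with a stabilised ylide, which should give the E cinnamate; the ylide is too weak a base to be quenched by the free phenol.

Step 3
Reactants: 3 ethyl (E)-3-[3-hydroxy-5-methoxy-4-(methoxymethoxy)phenyl]prop-2-enoate
Product: 4 ethyl 3-[3-hydroxy-5-methoxy-4-(methoxymethoxy)phenyl]propanoate
Conditions: H2 (1 atm), Pd/C (10%), EtOAc, rt
Reagents that add atoms: none
Why: Heterogeneous catalytic hydrogenation of the conjugated C=C bond; the aryl acetal, the ester and the arene are inert at one atmosphere and room temperature.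

Step 4
Reactants: 4 ethyl 3-[3-hydroxy-5-methoxy-4-(methoxymethoxy)phenyl]propanoate
Product: 5 3-[3-hydroxy-5-methoxy-4-(methoxymethoxy)phenyl]propan-1-ol
Conditions: LiAlH4 (2.5 equiv), THF, 0 °C → rt
Reagents that add atoms: none
Why: Hydride reduction of the ester to the primary alcohol; the phenol only consumes one hydride and the acetal is stable to the basic medium.

Step 5
Reactants: 5 3-[3-hydroxy-5-methoxy-4-(methoxymethoxy)phenyl]propan-1-ol
Product: 6 5-(3-hydroxypropyl)-3-methoxy-2-(methoxymethoxy)phenyl trifluoromethanesulfonate
Conditions: PhNTf2 (1.1 equiv), K2CO3 (2 equiv), DMF, rt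
Reagents that add atoms: N-phenylbis(trifluoromethanesulfonimide), O=S(=O)(N(c1ccccc1)S(=O)(=O)C(F)(F)F)C(F)(F)F
Why: Chemoselective O-sulfonylation; the triflimide transfers its triflyl group to the phenoxide formed by carbonate but not to the neutral primary alcohol, so the future C3a–OTf is installed without protecting the chain first.

Step 6
Reactants: 6 5-(3-hydroxypropyl)-3-methoxy-2-(methoxymethoxy)phenyl trifluoromethanesulfonate
Product: 7 5-[3-(tert-butyldimethylsilyloxy)propyl]-3-methoxy-2-(methoxymethoxy)phenyl trifluoromethanesulfonate
Conditions: TBSCl (1.2 equiv), imidazole (2 equiv), CH2Cl2, rt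
Reagents that add atoms: tert-butyldimethylsilyl chloride, CC(C)(C)[Si](C)(C)Cl
Why: Imidazole-promoted silylation of a primary alcohol; the aryl triflate and the acetal do not react, and the silyl ether keeps the chain hydroxyl out of the borate chemistry.

Step 7
Reactants: 8 4-bromo-2-methoxyphenol
Product: 9 1-(benzyloxy)-4-bromo-2-methoxybenzene
Conditions: BnBr (1.1 equiv), K2CO3 (1.5 equiv), DMF, rt
Reagents that add atoms: benzyl bromide, BrCc1ccccc1
Why: Williamson ether synthesis on the phenoxide; the benzyl ether withstands t-BuLi and keeps ring C electron-rich for the later ionisation at C2.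

Step 8
Reactants: 10 acenaphthoquinone
Product: 11 cis-1,2-dimethylacenaphthene-1,2-diol
Conditions: MeMgBr (2.5 equiv), THF, −78 °C → rt; recrystallisation
Reagents that add atoms: methylmagnesium bromide, C[Mg]Br
Why: Double Grignard addition to a 1,2-diketone; the second methyl is expected to enter anti to the bulky magnesium alkoxide of the first adduct, which should give mainly the cis (meso) diol, the only isomer able to span boron in a five-membered ester.

Step 9
Reactants: 12 benzyl propargyl ether; 11 cis-1,2-dimethylacenaphthene-1,2-diol
Product: 14 cis-1,2-dimethylacenaphthene-1,2-diyl (E)-3-(benzyloxy)prop-1-enylboronate, via catechol alkenylboronate 13 (not isolated)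
Conditions: catecholborane (1.1 equiv), Cy2BH (5 mol%), THF, rt; then 11 (1.0 equiv), rt
Reagents that add atoms: catecholborane, B1Oc2ccccc2O1
Why: Hydroboration of a terminal alkyne (syn addition, boron to the terminal carbon) gives the E alkenylboronate; transesterification with the di-tertiary diol 11 is driven by the stability of the dialkyl boronate and releases catechol.

Step 10
Reactants: 9 1-(benzyloxy)-4-bromo-2-methoxybenzene; 14 cis-1,2-dimethylacenaphthene-1,2-diyl (E)-3-(benzyloxy)prop-1-enylboronate; 7 5-[3-(tert-butyldimethylsilyloxy)propyl]-3-methoxy-2-(methoxymethoxy)phenyl trifluoromethanesulfonate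
Product: 17 cis-1,2-dimethylacenaphthene-1,2-diyl (1S,2R)-3-(benzyloxy)-1-(4-benzyloxy-3-methoxyphenyl)-2-{5-[3-(tert-butyldimethylsilyloxy)propyl]-3-methoxy-2-(methoxymethoxy)phenyl}propylboronate (anti isomer), via 4-benzyloxy-3-methoxyphenyllithium 15 (not isolated), via lithium borate complex 16 (not isolated)
Conditions: 9 (1.3 equiv), t-BuLi (2.6 equiv), Et2O, −78 °C; 14 (1.3 equiv), −78 °C → rt; then 7 (1.0 equiv), Pd(OAc)2 (3 mol%), Mandyphos ligand 1,1′-bis[bis(4-methoxy-3,5-dimethylphenyl)phosphino]-2,2′-bis[α-(dimethylamino)benzyl]ferrocene (3.6 mol%), NaOTf (2 equiv), THF, 60 °C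
Reagents that add atoms: none
Why: Bromine–lithium exchange gives 15, which adds to the boron of 14 to form the four-coordinate borate 16. Zerovalent palladium, formed in the flask from Pd(OAc)2 and the bisphosphine, inserts into the C–OTf bond of 7, and because triflate does not bind, the resulting divalent arylpalladium is cationic and binds the electron-rich C2=C3 bond of 16. The ring C aryl group then shifts from boron to C2 anti to palladium while palladium bonds C3 (1,2-metallate shift), and reductive elimination with retention forms C3–C3a; no ring is closed in this step. The closest known reaction type is the palladium/Mandyphos conjunctive cross-coupling of β-substituted alkenylboron ate complexes with aryl triflates, which gives anti products. C3 is set by the ligand, which selects the alkene face that palladium binds, and C2 follows from C3 through the stereospecific anti addition to the E alkene, hence the anti (1S,2R) isomer. The step needs the metallate shift to beat direct Suzuki–Miyaura transmetallation, which the hindered diol of 14 secures by shielding the boronate oxygens, while NaOTf removes bromide so that palladium stays cationic. It also needs reductive elimination to outrun β-elimination of the C9 benzyloxy group and of hydride, which a wide-bite-angle ferrocenyl bisphosphine on a crowded aryl(alkyl)palladium should favour.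

Step 11
Reactants: 17 cis-1,2-dimethylacenaphthene-1,2-diyl (1S,2R)-3-(benzyloxy)-1-(4-benzyloxy-3-methoxyphenyl)-2-{5-[3-(tert-butyldimethylsilyloxy)propyl]-3-methoxy-2-(methoxymethoxy)phenyl}propylboronate
Product: 18 (1S,2R)-3-(benzyloxy)-1-(4-benzyloxy-3-methoxyphenyl)-2-{5-[3-(tert-butyldimethylsilyloxy)propyl]-3-methoxy-2-(methoxymethoxy)phenyl}propan-1-ol
Conditions: NaOH (3 M aq.), H2O2 (30%), THF, 0 °C → rt
Reagents that add atoms: hydrogen peroxide, OO
Why: Oxidation of the C–B bond by hydroperoxide (1,2-shift of carbon from boron to oxygen) proceeds with retention, so C2–B becomes C2–OH of the same configuration; benzyl, acetal and silyl ethers tolerate cold aqueous base.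

Step 12
Reactants: 18 (1S,2R)-3-(benzyloxy)-1-(4-benzyloxy-3-methoxyphenyl)-2-{5-[3-(tert-butyldimethylsilyloxy)propyl]-3-methoxy-2-(methoxymethoxy)phenyl}propan-1-ol
Product: 20 3-[(2S,3R)-3-(benzyloxymethyl)-2-(4-benzyloxy-3-methoxyphenyl)-7-methoxy-2,3-dihydro-1-benzofuran-5-yl]propan-1-ol, via phenolic diol 19 (not isolated)
Conditions: HCl (1.25 M in MeOH), CH2Cl2, 0 °C → rt, dilute
Reagents that add atoms: none
Why: Acid-catalysed methanolysis of the acetal and the silyl ether frees the C7a phenol and the chain alcohol; the C2 hydroxyl, benzylic and para to the ring C benzyloxy group, ionises and the phenol adds to the cation (SN1 etherification, 5-exo-trig closure). The closure is reversible under these conditions, so C2 should settle trans to the C9 group whichever C2 epimer enters, while C3 is not touched.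

Step 13
Reactants: 20 3-[(2S,3R)-3-(benzyloxymethyl)-2-(4-benzyloxy-3-methoxyphenyl)-7-methoxy-2,3-dihydro-1-benzofuran-5-yl]propan-1-ol
Product: 21 3-[(2S,3R)-3-(benzyloxymethyl)-2-(4-benzyloxy-3-methoxyphenyl)-7-methoxy-2,3-dihydro-1-benzofuran-5-yl]propyl hydrogen sulfate
Conditions: SO3·pyridine (3 equiv), pyridine, 0 °C → rt; aq. NaHCO3
Reagents that add atoms: sulfur trioxide–pyridine complex, [O-]S(=O)(=O)[n+]1ccccc1
Why: O-Sulfation of the only free hydroxyl with the sulfur trioxide–amine complex; no acid is generated and the bicarbonate work-up should give the sodium alkyl sulfate.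

Step 14
Reactants: 21 3-[(2S,3R)-3-(benzyloxymethyl)-2-(4-benzyloxy-3-methoxyphenyl)-7-methoxy-2,3-dihydro-1-benzofuran-5-yl]propyl hydrogen sulfate
Product: 22 3-[(2S,3R)-2-(4-hydroxy-3-methoxyphenyl)-3-(hydroxymethyl)-7-methoxy-2,3-dihydro-1-benzofuran-5-yl]propyl hydrogen sulfate
Conditions: H2 (1 atm), Pd/C (10%), MeOH–EtOAc, rt, stopped at full debenzylation
Reagents that add atoms: none
Why: Catalytic hydrogenolysis of the aryl benzyl ether and the primary alkyl benzyl ether; the sulfate salt is inert, and the secondary, more hindered benzylic O1–C2 bond should be cleaved more slowly than the two benzyl ethers.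

## Compound list

1 | 5-hydroxyvanillin (3,4-dihydroxy-5-methoxybenzaldehyde) | COc1cc(C=O)cc(O)c1O | starting material
2 | 3-hydroxy-5-methoxy-4-(methoxymethoxy)benzaldehyde | COCOc1c(O)cc(C=O)cc1OC | intermediate
3 | ethyl (E)-3-[3-hydroxy-5-methoxy-4-(methoxymethoxy)phenyl]prop-2-enoate | CCOC(=O)/C=C/c1cc(O)c(OCOC)c(OC)c1 | intermediate
4 | ethyl 3-[3-hydroxy-5-methoxy-4-(methoxymethoxy)phenyl]propanoate | CCOC(=O)CCc1cc(O)c(OCOC)c(OC)c1 | intermediate
5 | 3-[3-hydroxy-5-methoxy-4-(methoxymethoxy)phenyl]propan-1-ol | OCCCc1cc(O)c(OCOC)c(OC)c1 | intermediate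
6 | 5-(3-hydroxypropyl)-3-methoxy-2-(methoxymethoxy)phenyl trifluoromethanesulfonate | COCOc1c(OC)cc(CCCO)cc1OS(=O)(=O)C(F)(F)F | intermediate
7 | 5-[3-(tert-butyldimethylsilyloxy)propyl]-3-methoxy-2-(methoxymethoxy)phenyl trifluoromethanesulfonate | COCOc1c(OC)cc(CCCO[Si](C)(C)C(C)(C)C)cc1OS(=O)(=O)C(F)(F)F | intermediate
8 | 4-bromo-2-methoxyphenol | COc1cc(Br)ccc1O | starting material
9 | 1-(benzyloxy)-4-bromo-2-methoxybenzene | COc1cc(Br)ccc1OCc1ccccc1 | intermediate
10 | acenaphthoquinone | O=C1C(=O)c2cccc3cccc1c23 | starting material
11 | cis-1,2-dimethylacenaphthene-1,2-diol | C[C@]1(O)c2cccc3cccc(c23)[C@@]1(C)O | intermediate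
12 | benzyl propargyl ether | C#CCOCc1ccccc1 | starting material
13 | 2-[(E)-3-(benzyloxy)prop-1-enyl]-1,3,2-benzodioxaborole | c1ccccc1COC/C=C/B1Oc2ccccc2O1 | intermediate (not isolated)
14 | cis-1,2-dimethylacenaphthene-1,2-diyl (E)-3-(benzyloxy)prop-1-enylboronate | c1ccccc1COC/C=C/B1O[C@@]2(C)c3cccc4cccc(c34)[C@@]2(C)O1 | intermediate
15 | 4-benzyloxy-3-methoxyphenyllithium | [Li]c1ccc(OCc2ccccc2)c(OC)c1 | intermediate (not isolated)
16 | lithium (4-benzyloxy-3-methoxyphenyl)[(E)-3-(benzyloxy)prop-1-enyl](cis-1,2-dimethylacenaphthene-1,2-diolato)borate | [Li+].COc1cc([B-]2(/C=C/COCc3ccccc3)O[C@@]3(C)c4cccc5cccc(c45)[C@@]3(C)O2)ccc1OCc1ccccc1 | intermediate (not isolated)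
17 | cis-1,2-dimethylacenaphthene-1,2-diyl (1S,2R)-3-(benzyloxy)-1-(4-benzyloxy-3-methoxyphenyl)-2-{5-[3-(tert-butyldimethylsilyloxy)propyl]-3-methoxy-2-(methoxymethoxy)phenyl}propylboronate | COc1cc([C@@H](B2O[C@@]3(C)c4cccc5cccc(c45)[C@@]3(C)O2)[C@@H](COCc2ccccc2)c2cc(CCCO[Si](C)(C)C(C)(C)C)cc(OC)c2OCOC)ccc1OCc1ccccc1 | intermediate
18 | (1S,2R)-3-(benzyloxy)-1-(4-benzyloxy-3-methoxyphenyl)-2-{5-[3-(tert-butyldimethylsilyloxy)propyl]-3-methoxy-2-(methoxymethoxy)phenyl}propan-1-ol | COc1cc([C@@H](O)[C@@H](COCc2ccccc2)c2cc(CCCO[Si](C)(C)C(C)(C)C)cc(OC)c2OCOC)ccc1OCc1ccccc1 | intermediate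
19 | (1S,2R)-3-(benzyloxy)-1-(4-benzyloxy-3-methoxyphenyl)-2-[2-hydroxy-5-(3-hydroxypropyl)-3-methoxyphenyl]propan-1-ol | COc1cc([C@@H](O)[C@@H](COCc2ccccc2)c2cc(CCCO)cc(OC)c2O)ccc1OCc1ccccc1 | intermediate (not isolated)
20 | 3-[(2S,3R)-3-(benzyloxymethyl)-2-(4-benzyloxy-3-methoxyphenyl)-7-methoxy-2,3-dihydro-1-benzofuran-5-yl]propan-1-ol | COc1cc([C@H]2Oc3c(OC)cc(CCCO)cc3[C@@H]2COCc2ccccc2)ccc1OCc1ccccc1 | intermediate
21 | 3-[(2S,3R)-3-(benzyloxymethyl)-2-(4-benzyloxy-3-methoxyphenyl)-7-methoxy-2,3-dihydro-1-benzofuran-5-yl]propyl hydrogen sulfate | COc1cc([C@H]2Oc3c(OC)cc(CCCOS(=O)(=O)O)cc3[C@@H]2COCc2ccccc2)ccc1OCc1ccccc1 | intermediate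
22 | 3-[(2S,3R)-2-(4-hydroxy-3-methoxyphenyl)-3-(hydroxymethyl)-7-methoxy-2,3-dihydro-1-benzofuran-5-yl]propyl hydrogen sulfate | COc1cc([C@H]2Oc3c(OC)cc(CCCOS(=O)(=O)O)cc3[C@@H]2CO)ccc1O | target

## Step count and least certain steps

Total step count: 14. Longest linear sequence: 11 steps (steps 1 to 6, then 10 to 14).

**Step 10 (key step).**
- What may go wrong: direct transmetallation of the borate to palladium (ordinary Suzuki–Miyaura coupling) instead of the metallate shift, helped by the β-substituent and by slow oxidative addition of the ortho-substituted triflate. β-Elimination of the C9 benzyloxy group from the C3-bound palladium before reductive elimination. Poor face selection, because the ligand has to read an allylic ether and a crowded aryl group.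
- Fallback, from 9, 12 and 7, back at 18: Sonogashira coupling of 9 with 12 (PdCl2(PPh3)2, CuI, Et3N, 70 °C) would give the alkyne 1-(benzyloxy)-4-[3-(benzyloxy)prop-1-ynyl]-2-methoxybenzene F1. Palladium-catalysed syn hydrostannation (Bu3SnH, PdCl2(PPh3)2, THF) should place tin on the carbon next to the CH2OBn group, where both the donor aryl group and the propargylic oxygen direct it, and give tributyl[(E)-3-(benzyloxy)-1-(4-benzyloxy-3-methoxyphenyl)prop-1-en-2-yl]stannane F2. Stille coupling with 7 (Pd(PPh3)4, CuI, LiCl, DMF, 80 °C) would give the trisubstituted stilbene (Z)-1-(benzyloxy)-4-[3-(benzyloxy)-2-{5-[3-(tert-butyldimethylsilyloxy)propyl]-3-methoxy-2-(methoxymethoxy)phenyl}prop-1-enyl]-2-methoxybenzene F3. Asymmetric hydroboration with the appropriate antipode of monoisopinocampheylborane (syn addition, boron to the less substituted C2, hydrogen to C3), followed by NaOH/H2O2, gives 18. Syn addition to this alkene geometry gives the same relative configuration as the anti diarylation, and here a stoichiometric chiral borane sets C3.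

**Step 12 (acid closure).**
- What may go wrong: loss of the C3 proton from the C2 cation, which removes material and would erase C3 if the alkene were protonated again. Stalling through reversible capture of the cation by methanol. Intermolecular attack of the cation on an electron-rich ring if the solution is too concentrated.
- Fallback, from 17, back at 20: the order of events is changed so that the phenol is unmasked while C2 still carries boron and cannot ionise. Methanolic HCl on 17 would give the phenol boronate cis-1,2-dimethylacenaphthene-1,2-diyl (1S,2R)-3-(benzyloxy)-1-(4-benzyloxy-3-methoxyphenyl)-2-[2-hydroxy-5-(3-hydroxypropyl)-3-methoxyphenyl]propylboronate F4. NaOH/H2O2 then gives 19 as an isolated compound. Ring closure of 19 with catalytic camphorsulfonic acid in CH2Cl2 over 4 Å molecular sieves at 0 °C gives 20, in an aprotic medium with no competing nucleophile and with an acid too weak to protonate an alkene.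

**Step 14 (final debenzylation).**
- What may go wrong: hydrogenolytic opening of the benzylic O1–C2 bond during the longer exposure that the primary alkyl benzyl ether needs, and loss of the sulfate if the catalyst surface is acidic.
- Fallback, from 17, back at 22: the hydrogenolysis is moved to a stage where ring B does not yet exist, and the endgame finishes with fluoride.
  - H2 over Pd/C in EtOAc on 17 would give the debenzylated boronate cis-1,2-dimethylacenaphthene-1,2-diyl (1S,2R)-3-hydroxy-1-(4-hydroxy-3-methoxyphenyl)-2-{5-[3-(tert-butyldimethylsilyloxy)propyl]-3-methoxy-2-(methoxymethoxy)phenyl}propylboronate F5.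
  - TBDPSCl and imidazole in DMF silylate the phenol and the C9 hydroxyl to give the bis-silyl boronate cis-1,2-dimethylacenaphthene-1,2-diyl (1S,2R)-3-(tert-butyldiphenylsilyloxy)-1-[4-(tert-butyldiphenylsilyloxy)-3-methoxyphenyl]-2-{5-[3-(tert-butyldimethylsilyloxy)propyl]-3-methoxy-2-(methoxymethoxy)phenyl}propylboronate F6.
  - H2O2 in THF with pH 7 phosphate buffer, which spares the aryl silyl ether, gives the alcohol (1S,2R)-3-(tert-butyldiphenylsilyloxy)-1-[4-(tert-butyldiphenylsilyloxy)-3-methoxyphenyl]-2-{5-[3-(tert-butyldimethylsilyloxy)propyl]-3-methoxy-2-(methoxymethoxy)phenyl}propan-1-ol F7.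
  - Methanolic HCl as in step 12 cleaves the acetal and the tert-butyldimethylsilyl ether, should leave the two more robust silyl ethers, and closes the ring to 3-[(2S,3R)-3-(tert-butyldiphenylsilyloxymethyl)-2-[4-(tert-butyldiphenylsilyloxy)-3-methoxyphenyl]-7-methoxy-2,3-dihydro-1-benzofuran-5-yl]propan-1-ol F8. The ring C silyloxy group still stabilises the C2 cation.
  - SO3·pyridine gives 3-[(2S,3R)-3-(tert-butyldiphenylsilyloxymethyl)-2-[4-(tert-butyldiphenylsilyloxy)-3-methoxyphenyl]-7-methoxy-2,3-dihydro-1-benzofuran-5-yl]propyl hydrogen sulfate F9.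
  - Bu4NF in THF, followed by exchange to the sodium salt, gives 22.

**Step 1 (regioselective acetal formation).**
- What may go wrong: alkylation of both phenols or of the 3-hydroxyl, since chloromethyl methyl ether is very reactive and discriminates less than a benzyl halide.
- Fallback, from 1, back at 4: the less acidic, more nucleophilic 3-oxygen is blocked first through the dianion. NaH (2.2 equiv) in DMSO followed by BnBr (1.0 equiv) would give 3-(benzyloxy)-4-hydroxy-5-methoxybenzaldehyde F10. MOMCl and K2CO3 then give 3-(benzyloxy)-5-methoxy-4-(methoxymethoxy)benzaldehyde F11. Wittig olefination as in step 2 gives ethyl (E)-3-[3-(benzyloxy)-5-methoxy-4-(methoxymethoxy)phenyl]prop-2-enoate F12. Hydrogenation over Pd/C saturates the alkene and removes the benzyl group in one operation to give 4.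

## Further compounds

F1 | step 10 | 1-(benzyloxy)-4-[3-(benzyloxy)prop-1-ynyl]-2-methoxybenzene | COc1cc(C#CCOCc2ccccc2)ccc1OCc1ccccc1
F2 | step 10 | tributyl[(E)-3-(benzyloxy)-1-(4-benzyloxy-3-methoxyphenyl)prop-1-en-2-yl]stannane | COc1cc(/C=C(/[Sn](CCCC)(CCCC)CCCC)COCc2ccccc2)ccc1OCc1ccccc1
F3 | step 10 | (Z)-1-(benzyloxy)-4-[3-(benzyloxy)-2-{5-[3-(tert-butyldimethylsilyloxy)propyl]-3-methoxy-2-(methoxymethoxy)phenyl}prop-1-enyl]-2-methoxybenzene | COc1cc(/C=C(/c2cc(CCCO[Si](C)(C)C(C)(C)C)cc(OC)c2OCOC)COCc2ccccc2)ccc1OCc1ccccc1
F4 | step 12 | cis-1,2-dimethylacenaphthene-1,2-diyl (1S,2R)-3-(benzyloxy)-1-(4-benzyloxy-3-methoxyphenyl)-2-[2-hydroxy-5-(3-hydroxypropyl)-3-methoxyphenyl]propylboronate | COc1cc([C@@H](B2O[C@@]3(C)c4cccc5cccc(c45)[C@@]3(C)O2)[C@@H](COCc2ccccc2)c2cc(CCCO)cc(OC)c2O)ccc1OCc1ccccc1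
F5 | step 14 | cis-1,2-dimethylacenaphthene-1,2-diyl (1S,2R)-3-hydroxy-1-(4-hydroxy-3-methoxyphenyl)-2-{5-[3-(tert-butyldimethylsilyloxy)propyl]-3-methoxy-2-(methoxymethoxy)phenyl}propylboronate | COc1cc([C@@H](B2O[C@@]3(C)c4cccc5cccc(c45)[C@@]3(C)O2)[C@@H](CO)c2cc(CCCO[Si](C)(C)C(C)(C)C)cc(OC)c2OCOC)ccc1O
F6 | step 14 | cis-1,2-dimethylacenaphthene-1,2-diyl (1S,2R)-3-(tert-butyldiphenylsilyloxy)-1-[4-(tert-butyldiphenylsilyloxy)-3-methoxyphenyl]-2-{5-[3-(tert-butyldimethylsilyloxy)propyl]-3-methoxy-2-(methoxymethoxy)phenyl}propylboronate | COc1cc([C@@H](B2O[C@@]3(C)c4cccc5cccc(c45)[C@@]3(C)O2)[C@@H](CO[Si](c2ccccc2)(c2ccccc2)C(C)(C)C)c2cc(CCCO[Si](C)(C)C(C)(C)C)cc(OC)c2OCOC)ccc1O[Si](c1ccccc1)(c1ccccc1)C(C)(C)C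
F7 | step 14 | (1S,2R)-3-(tert-butyldiphenylsilyloxy)-1-[4-(tert-butyldiphenylsilyloxy)-3-methoxyphenyl]-2-{5-[3-(tert-butyldimethylsilyloxy)propyl]-3-methoxy-2-(methoxymethoxy)phenyl}propan-1-ol | COc1cc([C@@H](O)[C@@H](CO[Si](c2ccccc2)(c2ccccc2)C(C)(C)C)c2cc(CCCO[Si](C)(C)C(C)(C)C)cc(OC)c2OCOC)ccc1O[Si](c1ccccc1)(c1ccccc1)C(C)(C)C
F8 | step 14 | 3-[(2S,3R)-3-(tert-butyldiphenylsilyloxymethyl)-2-[4-(tert-butyldiphenylsilyloxy)-3-methoxyphenyl]-7-methoxy-2,3-dihydro-1-benzofuran-5-yl]propan-1-ol | COc1cc([C@H]2Oc3c(OC)cc(CCCO)cc3[C@@H]2CO[Si](c2ccccc2)(c2ccccc2)C(C)(C)C)ccc1O[Si](c1ccccc1)(c1ccccc1)C(C)(C)C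
F9 | step 14 | 3-[(2S,3R)-3-(tert-butyldiphenylsilyloxymethyl)-2-[4-(tert-butyldiphenylsilyloxy)-3-methoxyphenyl]-7-methoxy-2,3-dihydro-1-benzofuran-5-yl]propyl hydrogen sulfate | COc1cc([C@H]2Oc3c(OC)cc(CCCOS(=O)(=O)O)cc3[C@@H]2CO[Si](c2ccccc2)(c2ccccc2)C(C)(C)C)ccc1O[Si](c1ccccc1)(c1ccccc1)C(C)(C)C
F10 | step 1 | 3-(benzyloxy)-4-hydroxy-5-methoxybenzaldehyde | COc1cc(C=O)cc(OCc2ccccc2)c1O
F11 | step 1 | 3-(benzyloxy)-5-methoxy-4-(methoxymethoxy)benzaldehyde | COCOc1c(OC)cc(C=O)cc1OCc1ccccc1
F12 | step 1 | ethyl (E)-3-[3-(benzyloxy)-5-methoxy-4-(methoxymethoxy)phenyl]prop-2-enoate | CCOC(=O)/C=C/c1cc(OC)c(OCOC)c(OCc2ccccc2)c1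
A1 | alternative 1 | (Z)-3-(4-hydroxy-3-methoxyphenyl)-2-{2-hydroxy-3-methoxy-5-[3-(tert-butyldimethylsilyloxy)propyl]phenyl}prop-2-enyl acetate | COc1cc(/C=C(/c2cc(CCCO[Si](C)(C)C(C)(C)C)cc(OC)c2O)COC(C)=O)ccc1O
A2 | alternative 1 | trans 3-(acetoxymethyl)-2-(4-hydroxy-3-methoxyphenyl)-7-methoxy-5-[3-(tert-butyldimethylsilyloxy)propyl]-2,3-dihydrobenzofuran | COc1cc([C@H]2Oc3c(OC)cc(CCCO[Si](C)(C)C(C)(C)C)cc3[C@@H]2COC(C)=O)ccc1O
A3 | alternative 2 | 1-(4-benzyloxy-3-methoxyphenyl)-2-(benzyloxymethyl)but-3-ynyl (triethylsilyl)ethynyl ether, configured as C2 and C3 of the target | COc1cc([C@@H](OC#C[Si](CC)(CC)CC)[C@@H](COCc2ccccc2)C#C)ccc1OCc1ccccc1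
A4 | alternative 2 | tert-butyldimethyl(pent-4-ynyloxy)silane | C#CCCCO[Si](C)(C)C(C)(C)C
A5 | alternative 2 | trans 2-(4-benzyloxy-3-methoxyphenyl)-3-(benzyloxymethyl)-5-[3-(tert-butyldimethylsilyloxy)propyl]-7-(triethylsilyl)-2,3-dihydrobenzofuran | COc1cc([C@H]2Oc3c([Si](CC)(CC)CC)cc(CCCO[Si](C)(C)C(C)(C)C)cc3[C@@H]2COCc2ccccc2)ccc1OCc1ccccc1
A6 | alternative 3 | tert-butyl{[trans-5-(4-benzyloxy-3-methoxyphenyl)-4-(benzyloxymethyl)-4,5-dihydrofuran-2-yl]oxy}dimethylsilane | COc1cc([C@H]2OC(O[Si](C)(C)C(C)(C)C)=C[C@@H]2COCc2ccccc2)ccc1OCc1ccccc1
A7 | alternative 3 | methyl 3-bromo-2-oxo-2H-pyran-5-carboxylate | COC(=O)C1=COC(=O)C(Br)=C1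
A8 | alternative 3 | methyl trans 2-(4-benzyloxy-3-methoxyphenyl)-3-(benzyloxymethyl)-7-bromo-2,3-dihydrobenzofuran-5-carboxylate | COc1cc([C@H]2Oc3c(Br)cc(C(=O)OC)cc3[C@@H]2COCc2ccccc2)ccc1OCc1ccccc1
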